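**Assumptions (one line each)**
- The chiral acid used in Step 5 is taken as the enantiomer that delivers the (R) centre at C3. The CIP label of the target SMILES is (3R), checked by hand.
- Both prenyl-bearing carbons sit between two oxygens, so both aryl halves come from 2-prenylresorcinol units.

**Retrosynthesis**
- Target ← remove the two B-ring methyl ethers (late nucleophilic demethylation) ← 7-hydroxychroman, built last by intramolecular Mitsunobu O-alkylation of a 1,2-diarylpropan-1-ol.
- The C3 stereocentre and the C4–C4a bond form together in one desymmetrizing step: an enantiotopic-selective Friedel–Crafts ring-opening of an achiral, mirror-symmetric 3-aryloxetane by 2-prenylresorcinol.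
- The oxetane comes from Ni-catalysed coupling of an aryl bromide with 3-iodooxetane. Both aryl halves come from 2-prenyl-1,3-dimethoxybenzene, made from cheap 1,3-dimethoxybenzene by C2-lithiation and prenylation.
- Ring order: the oxetane forms first (transient, symmetric), is opened to give the stereocentre, and the chroman ring closes last.

---

**Step 1**
Reactants: 1 (1,3-dimethoxybenzene); 2 (prenyl bromide, 1-bromo-3-methylbut-2-ene)
Product: 3 (2-prenyl-1,3-dimethoxybenzene)
Conditions: n-BuLi, THF, 0 °C → rt; then CuI (10 mol%), 2, −40 °C → rt
Reagents that add atoms: prenyl bromide, CC(C)=CCBr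
Why: Directed ortho-metalation puts lithium at C2 between the two OMe groups, and Cu(I) steers alkylation to the linear SN2 prenyl product rather than the SN2′ product.

**Step 2**
Reactants: 3; 4 (N-bromosuccinimide)
Product: 5 (4-bromo-2-prenyl-1,3-dimethoxybenzene, i.e. 1-bromo-2,4-dimethoxy-3-prenylbenzene)
Conditions: 4 (1.0 equiv), MeCN, 0 °C, dark, 1 h
Reagents that add atoms: NBS, O=C1CCC(=O)N1Br
Why: Ionic electrophilic aromatic bromination occurs at C4, which is ortho to one OMe and para to the other, and outruns attack on the trisubstituted prenyl alkene at 0 °C in polar solvent.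

**Step 3**
Reactants: 5; 6 (3-iodooxetane)
Product: 7 (3-(2,4-dimethoxy-3-prenylphenyl)oxetane, achiral and mirror-symmetric)
Conditions: NiI2 (10 mol%), 4,4′-di-tert-butylbipyridine (10 mol%), Zn, DMA, 60 °C
Reagents that add atoms: 3-iodooxetane, IC1COC1
Why: Nickel-catalysed cross-electrophile (Weix-type) coupling joins an aryl bromide to a secondary alkyl iodide through a radical pathway that leaves the strained oxetane intact, and C3 is the only sp3 carbon formed, so no stereocentre is created.

**Step 4**
Reactants: 3
Product: 8 (2-prenylresorcinol, 2-(3-methylbut-2-en-1-yl)benzene-1,3-diol)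
Conditions: NaSEt, DMF, 130 °C, 3 h
Reagents that add atoms: none
Why: Thiolate SN2 attack at the methyl groups cleaves aryl methyl ethers (nucleophilic demethylation) and leaves the prenyl alkene untouched, unlike strong Lewis acids that cyclise prenylphenols.

**Step 5 (key step)**
Reactants: 7; 8 (3 equiv)
Product: 9 ((2R)-2-(2,4-dimethoxy-3-prenylphenyl)-3-(2,4-dihydroxy-3-prenylphenyl)propan-1-ol)
Conditions: chiral imidodiphosphorimidate (IDPi) Brønsted acid (5 mol%), toluene, 4 Å MS, −20 °C, 72 h
Reagents that add atoms: none (the catalyst is not incorporated)
Why: Proposed new method: the chiral acid activates the oxetane oxygen by H-bonding or protonation while its conjugate base anchors a resorcinol OH. The most nucleophilic carbon of 8, C4 (para to one OH, ortho to the other), then attacks only one of the two enantiotopic oxetane CH2 groups in an SN2-type Friedel–Crafts ring-opening. The C–C bond and the C3 stereocentre are therefore set together, and the achiral 3-aryloxetane becomes a single enantiomer of the 2-aryl-propan-1-ol. Excess 8 suppresses dimerisation of 7, and H-bond anchoring of the phenol favours C-alkylation over O-alkylation. The closest known reactions are chiral-phosphoric-acid desymmetrization of 3-substituted oxetanes (with S- and N-nucleophiles) and Friedel–Crafts ring-opening of oxetanes and epoxides by electron-rich arenes.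

**Step 6**
Reactants: 9
Product: 10 ((3R)-3-(2,4-dimethoxy-3-prenylphenyl)-8-prenylchroman-7-ol)
Conditions: PPh3 (1.5 equiv), DIAD (1.5 equiv), THF (0.01 M), 0 °C → rt
Reagents that add atoms: none (PPh3 and DIAD are not incorporated)
Why: Intramolecular Mitsunobu etherification closes a six-membered ring (6-exo-tet) by the phenol ortho to the new benzylic CH2 attacking the activated primary carbinol. The para OH cannot reach, high dilution disfavours intermolecular reaction, and the reacting carbon is CH2, so the C3 stereocentre is untouched.

**Step 7**
Reactants: 10
Product: 11 (Kanzonol X)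
Conditions: NaSEt (10 equiv), DMF, 130 °C, 2 h; then aq. NH4Cl work-up
Reagents that add atoms: none
Why: Thiolate removes the two B-ring methyl groups by SN2 at methyl. The chroman ring CH2–OAr is a slower SN2 site, the prenyl alkenes survive, and C3–H is benzylic with no anion-stabilising neighbour, so it does not epimerise.

---

**Compound list**

| No. | Name | SMILES | Role |
|---|---|---|---|
| 1 | 1,3-Dimethoxybenzene | COc1cccc(OC)c1 | starting material |
| 2 | Prenyl bromide | CC(C)=CCBr | starting material |
| 3 | 2-Prenyl-1,3-dimethoxybenzene | CC(C)=CCc1c(OC)cccc1OC | intermediate |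
| 4 | N-Bromosuccinimide | O=C1CCC(=O)N1Br | starting material |
| 5 | 1-Bromo-2,4-dimethoxy-3-prenylbenzene | CC(C)=CCc1c(OC)ccc(Br)c1OC | intermediate |
| 6 | 3-Iodooxetane | IC1COC1 | starting material |
| 7 | 3-(2,4-Dimethoxy-3-prenylphenyl)oxetane | CC(C)=CCc1c(OC)ccc(C2COC2)c1OC | intermediate |
| 8 | 2-Prenylresorcinol | CC(C)=CCc1c(O)cccc1O | intermediate |
| 9 | (2R)-2-(2,4-Dimethoxy-3-prenylphenyl)-3-(2,4-dihydroxy-3-prenylphenyl)propan-1-ol | OC[C@H](Cc1ccc(O)c(CC=C(C)C)c1O)c1ccc(OC)c(CC=C(C)C)c1OC | intermediate |
| 10 | (3R)-3-(2,4-Dimethoxy-3-prenylphenyl)-8-prenylchroman-7-ol | CC(C)=CCc1c(OC)ccc([C@@H]2COc3c(ccc(O)c3CC=C(C)C)C2)c1OC | intermediate |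
| 11 | Kanzonol X | CC(C)=CCc1c(O)ccc([C@@H]2COc3c(ccc(O)c3CC=C(C)C)C2)c1O | target |

Atom check: 11 is C25H30O4 (isoflavan C15 plus two C5 prenyl groups). Compound 9 and the CH2OH carbon become C2 of the chroman, so their configurations correspond, and 11 matches the target SMILES.

**Total steps:** 7
**Longest linear sequence:** 6 steps (1 → 3 → 5 → 7 → 9 → 10 → 11; Step 4 is a parallel one-step branch from 3 that joins at Step 5)

**Three steps most likely to fail, with fallbacks**
1. **Step 5 (asymmetric Friedel–Crafts opening).** Risks are low ee, O-alkylation of the resorcinol, phenonium-type racemisation through the electron-rich B ring, and acid cyclisation of the prenylphenol. Fallback: make racemic 9 with Sc(OTf)3- or BF3-catalysed opening, carry on to racemic 10, and separate the enantiomers by preparative chiral-stationary-phase HPLC before demethylation. This replaces asymmetric catalysis with resolution.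
2. **Step 3 (Ni coupling of the hindered, electron-rich aryl bromide with 3-iodooxetane).** Risks are low yield, homocoupling, and Lewis-acid opening of the oxetane. Fallback: convert 5 to the arylboronic acid (n-BuLi, B(OiPr)3) and run a Ni-catalysed Suzuki coupling with 6 (NiI2, trans-2-aminocyclohexanol, iPrOH). This reverses the polarity of the coupling partners.
3. **Step 7 (global demethylation).** Risks are thiolate cleavage of the chroman CH2–OAr bond and damage to the prenyl groups. Fallback: redo the route with bis-MOM-protected B-ring and resorcinol building blocks (C2-lithiation of 1,3-bis(MOMO)benzene, prenylation, bromination), so the final deprotection is mild acid (HCl/MeOH, rt) instead of thiolate at 130 °C.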